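## Analysis of the target

The target (C28H24O6) is a macrocyclic bis(bibenzyl): four benzene rings joined in a cycle by two CH2CH2 bridges and two diaryl ether oxygens. Ring A carries the bridge to ring D at C1, the ether oxygen to ring B at C3 and free hydroxyls at C4 and C5. Ring B is a para-phenylene (oxygen at C1, bridge to ring C at C4). Ring C carries that bridge at C1, the ether oxygen to ring D at C2 and hydroxyls at C3 and C4. Ring D is an ortho-phenylene (oxygen at C1, bridge to ring A at C2). Counted through the shortest paths the macrocycle has 17 members (3 atoms of ring A, O, 4 of ring B, 2 CH2, 2 of ring C, O, 2 of ring D, 2 CH2). There is no stereocentre and no double bond outside the arenes, so nothing stereochemical has to be set or related. The two catechol units oxidise readily in air, above all in base, so the four hydroxyls should be unveiled in the last step. The difficulty lies in closing the cyclophane ring and in telling apart six oxygens that sit in two contiguous triads, one of each triad being an ether. The strategy rests on the ring A C3–O–ring B C1 ether: ring B C2 and C6 carry only hydrogen, so a nitro group can sit on C2 for a while, activate C1 towards substitution of fluoride, and then be removed.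

## Retrosynthetic reasoning

**19 to 18.** The four phenols are masked as methyl ethers to the end. Methyl ethers survive every base, hydride, acid and hydrogenation of the route, and one Lewis-acid ether cleavage removes all four without touching the diaryl ether bonds, which have no sp3 carbon on oxygen.

**18 to 15 (through 16 and 17).** The hydrogen at ring B C2 of 18 is traced back to a nitro group in 15. Forward, the nitro group is reduced to aniline 16, which is diazotised to 17 and reduced with loss of nitrogen. This costs two steps but buys an electrophilic ring B for the ring closure.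

**15 to 14, the key disconnection.** The bond between the ring A C3 oxygen and ring B C1 is cut. This is the least hindered junction of the macrocycle: ring B C1 has only the nitro group beside it, whereas the other ether oxygen sits on ring C C2 between a bridge and a methoxy group. Cutting here gives a seco compound with one phenol on ring A and one fluorine ortho to nitro on ring B. The forward reaction is a metal-free, irreversible addition–elimination that can only form the bond at the fluorine-bearing carbon.

**14 to 13.** The ring A phenol has to be masked until the ring closure, because it would otherwise compete in the earlier intermolecular ether formation. A methoxymethyl acetal is chosen: it withstands the carbonate and fluoride of that earlier substitution, which a silyl ether would not, and it is cleaved by acid, which the fluoronitroarene tolerates.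

**13 to 12 to 8 and 10.** The ring C–ring B bridge is cut at its central C–C bond as a stilbene, made by olefination of aldehyde 8 with the phosphonium salt 10, itself from benzylic bromide 9. Ring B is brought in last so that the fluoronitroarene meets as few reagents as possible. The alkene of 12 must then be saturated by a concerted, metal-free hydrogen transfer that leaves the nitro group and the C–F bond alone.

**8 to 6 and 7.** The ring C C2–O bond to ring D is cut. In fluoroaldehyde 7 the formyl group ortho to fluorine activates exactly this carbon for substitution by the phenol 6. The same formyl group is afterwards the handle for the bridge to ring B, so no functional-group interchange is needed.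

**6 to 5 to 2 and 3.** The ring A–ring D bridge is cut as a stilbene as well. Aldehyde 2, the protected form of commercial 1, is olefinated with the ylide 4 of the hydroxybenzyl phosphonium salt 3. Because no nitro group, halogen or benzyl ether is present yet, stilbene 5 can simply be hydrogenated to 6.

## Alternatives that were turned down

**Alternative 1: anodic phenol coupling for the same ether.** The ring A C3–O bond is cut with reversed roles: the oxygen belongs to a ring B phenol and ring A is the carbon partner. Forward, the bis(halophenol) A1 (ring A as 3,5-dibromo-4-hydroxyphenyl, ring B as 3,5-dichloro-4-hydroxyphenyl) would be electrolysed at constant current and the coupled dienone reduced with zinc in the same operation. This would give the macrocyclic bromophenol ether A2 with loss of one bromine.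
- For it: the coupling mimics the likely biogenesis, needs no activating group that must later be excised through an aniline, and delivers the ring A C4 hydroxyl free.
- Against it: in A2 ring A C5 carries bromine where the target carries hydroxyl, so a C–Br to C–O exchange on the macrocycle is needed, in addition to removal of two chlorines and demethylation. A1 holds four aryl halides, which excludes catalytic hydrogenation for both bridges. The electrolysis must oxidise one phenol selectively beside a second phenol and the electron-rich ring C, and phenoxy radical or cation chemistry opens C–C coupling and quinone formation as competing paths.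
- Comparison: it is the stronger strategy in atom economy at the closure and in closeness to biosynthesis. The chosen strategy offers instead a two-electron polar closure with exactly one nucleophile and one electrophile, the ring A oxygenation already in place from commercial aldehyde 1, and three routine steps after the ring is closed against at least four.

**Alternative 2: Friedel–Crafts macrocyclisation onto ring C.** The C–C bond between ring C C1 and the neighbouring bridge carbon is cut, with both diaryl ethers already in place. Forward, the arylacetic acid A3 would be converted in the flask into its acid chloride A4, which under a Lewis acid at high dilution would acylate ring C C1 to give the macrocyclic deoxybenzoin A5.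
- For it: the ring is closed by a C–C bond, both ethers are made intermolecularly where they can be forced, and no nitro group or diazonium salt appears.
- Against it: ring C of A3 is a 1-aryloxy-2,3-dimethoxybenzene with three free positions. C1 (para to the C4 methoxy, ortho to the aryloxy group) is electronically favoured but the most hindered, and C5 (para to the aryloxy oxygen, ortho to methoxy) is a serious competitor. The para position of ring D and intermolecular acylation compete as well, and arylacetyl chlorides tend to form ketenes. The ketone of A5 must afterwards be deoxygenated before demethylation.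
- Comparison: on the number of steps after ring closure it is as strong as the chosen route, and it is stronger in avoiding the nitro detour. The chosen strategy offers instead absolute site control, because the new bond can form only at the carbon that bears fluorine, whereas the acylation depends on the relative nucleophilicity of several arene positions.

**Alternative 3: pyrone–ynol ether Diels–Alder reaction that builds ring B.** Ring B itself is disconnected at its C1–C2 and C5–C6 bonds, leaving in A6 an ethynyl ether on the ring A C3 oxygen and a 2-pyrone acylated at C5 by the ring C arylacetyl unit. Forward, heating A6 at high dilution would give an intramolecular inverse-demand cycloaddition of the aryloxyalkyne across pyrone C3 and C6. Decarboxylative aromatisation would then give A7, the macrocyclic deoxybenzoin with the carbonyl on ring B.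
- For it: ring B and the macrocycle arise in one operation; matching of the nucleophilic terminal alkyne carbon with the electrophilic pyrone C6 fixes the para relationship; the reaction is irreversible; only the ketone is left to remove.
- Against it: A6 needs an aryl ethynyl ether on a hindered, electron-rich phenol, reached in several steps and fragile towards heat and water, and a 5-acylpyrone with an acidic CH2 between carbonyl and ring C. The cycloaddition must pass through a macrocyclic transition state at temperatures where ynol ethers polymerise, and ketone deoxygenation follows.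
- Comparison: it is stronger in the number of bonds formed in the key step. The chosen strategy offers instead a precursor assembled from four commercial arenes by standard olefination and substitution chemistry, so that the risk is concentrated in the ring closure alone.

Key step: step 9

Remark on the chemistry: stilbenes 5 and 12 are expected as mixtures of alkene isomers; both double bonds are saturated in the following step, so their SMILES carry no geometry descriptor.

## Route

Step 1
Reactants: 1 3-hydroxy-4,5-dimethoxybenzaldehyde
Product: 2 3,4-dimethoxy-5-(methoxymethoxy)benzaldehyde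
Conditions: MOMCl, iPr2NEt, CH2Cl2, 0 °C to rt
Reagents that add atoms: chloromethyl methyl ether, COCCl
Why: O-alkylation of the phenol by the reactive α-chloro ether (MOM protection, Williamson type); the acetal resists the base, fluoride, hydride and hydrogenation used later and is removed by acid, whereas a silyl ether would be cleaved by the fluoride set free in step 4.

Step 2
Reactants: 2 3,4-dimethoxy-5-(methoxymethoxy)benzaldehyde; 3 (2-hydroxybenzyl)triphenylphosphonium bromide
Product: 5 2-[2-(3,4-dimethoxy-5-(methoxymethoxy)phenyl)ethenyl]phenol (E/Z mixture), via potassium phenoxide ylide 4 (not isolated)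
Conditions: 3, KOtBu (2.3 equiv), THF, 0 °C; then 2, 0 °C to rt
Reagents that add atoms: none
Why: Wittig olefination; two equivalents of base take the phenol and the benzylic proton of 3, and the resulting ylide 4 condenses with the aldehyde, the alkene geometry being irrelevant because the double bond is saturated next.

Step 3
Reactants: 5 2-[2-(3,4-dimethoxy-5-(methoxymethoxy)phenyl)ethenyl]phenol
Product: 6 2-[2-(3,4-dimethoxy-5-(methoxymethoxy)phenyl)ethyl]phenol
Conditions: H2 (1 atm), 10% Pd/C, EtOAc, rt
Reagents that add atoms: none
Why: Heterogeneous catalytic hydrogenation of the stilbene; the acetal, the methyl ethers and the phenol are inert, and no halogen, nitro group or benzyl ether is present at this stage.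

Step 4
Reactants: 6 2-[2-(3,4-dimethoxy-5-(methoxymethoxy)phenyl)ethyl]phenol; 7 2-fluoro-3,4-dimethoxybenzaldehyde
Product: 8 2-{2-[2-(3,4-dimethoxy-5-(methoxymethoxy)phenyl)ethyl]phenoxy}-3,4-dimethoxybenzaldehyde
Conditions: K2CO3, DMF, 130 °C
Reagents that add atoms: none
Why: Intermolecular SNAr: the phenoxide of 6 adds to the fluorine-bearing carbon ortho to the formyl group, which stabilises the Meisenheimer complex, and fluoride leaves; 6 has a single phenol and the MOM acetal is stable to carbonate and fluoride.

Step 5
Reactants: 9 4-(bromomethyl)-1-fluoro-2-nitrobenzene (4-fluoro-3-nitrobenzyl bromide)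
Product: 10 (4-fluoro-3-nitrobenzyl)triphenylphosphonium bromide
Conditions: PPh3, toluene, 60 °C
Reagents that add atoms: triphenylphosphine, c1ccc(cc1)P(c1ccccc1)c1ccccc1
Why: SN2 quaternisation of the phosphine at the benzylic bromide, far faster than any attack on the aryl fluoride; the salt should precipitate from toluene.

Step 6
Reactants: 8 2-{2-[2-(3,4-dimethoxy-5-(methoxymethoxy)phenyl)ethyl]phenoxy}-3,4-dimethoxybenzaldehyde; 10 (4-fluoro-3-nitrobenzyl)triphenylphosphonium bromide
Product: 12 1-[2-(4-fluoro-3-nitrophenyl)ethenyl]-2-{2-[2-(3,4-dimethoxy-5-(methoxymethoxy)phenyl)ethyl]phenoxy}-3,4-dimethoxybenzene (E/Z mixture), via (4-fluoro-3-nitrobenzylidene)triphenylphosphorane 11 (not isolated)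
Conditions: 10, NaN(SiMe3)2, THF, −78 °C; then 8, −78 °C to rt
Reagents that add atoms: none
Why: Wittig olefination with a preformed semi-stabilised ylide; complete deprotonation at low temperature by a hindered amide leaves no nucleophile for the aryl fluoride, and in the ylide the carbanionic carbon para to fluorine makes that ring a poor SNAr acceptor.

Step 7
Reactants: 12 seco stilbene MOM ether (as named in step 6)
Product: 13 1-[2-(4-fluoro-3-nitrophenyl)ethyl]-2-{2-[2-(3,4-dimethoxy-5-(methoxymethoxy)phenyl)ethyl]phenoxy}-3,4-dimethoxybenzene
Conditions: 2-nitrobenzenesulfonylhydrazide (excess, in portions), Et3N, CH2Cl2, rt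
Reagents that add atoms: none
Why: Diimide reduction: concerted syn transfer of two hydrogens to the nonpolar C=C, which leaves the nitro group and the C–F bond untouched where catalytic hydrogenation would not; generating diimide at room temperature avoids hot nucleophilic media.

Step 8
Reactants: 13 seco bibenzyl MOM ether (as named in step 7)
Product: 14 5-{2-[2-(6-(2-(4-fluoro-3-nitrophenyl)ethyl)-2,3-dimethoxyphenoxy)phenyl]ethyl}-2,3-dimethoxyphenol
Conditions: conc. HCl (cat.), MeOH–THF, 45 °C
Reagents that add atoms: none
Why: Acid-catalysed cleavage of the MOM acetal by transacetalisation to methanol; under acid no nucleophile is strong enough to displace the activated fluoride, and methyl and diaryl ethers are stable.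

Step 9
Reactants: 14 5-{2-[2-(6-(2-(4-fluoro-3-nitrophenyl)ethyl)-2,3-dimethoxyphenoxy)phenyl]ethyl}-2,3-dimethoxyphenol
Product: 15 macrocyclic nitro diaryl ether tetramethyl ether (17-membered ring; NO2 on ring B C2, ortho to the ring A–O–ring B oxygen; OMe on ring A C4, C5 and ring C C3, C4)
Conditions: K2CO3 (5 equiv), dry DMF, 45 °C, slow addition of 14, final 0.003 M
Reagents that add atoms: none
Why: Carbonate deprotonates the only phenol of 14; the ring A C3 phenoxide adds to ring B C1, the carbon that bears fluorine and lies ortho to nitro, giving a Meisenheimer complex whose charge rests on the nitro oxygens, and loss of fluoride restores the arene (addition–elimination SNAr). The closest known reaction type is the intramolecular SNAr etherification of phenoxides onto ortho-nitrofluoroarenes used to close macrocyclic diaryl ethers. The one ring formed is the 17-membered macrocycle, closed by attack of the tethered oxygen on an aromatic sp2 carbon with the breaking C–F bond outside the new ring, so no small-ring stereoelectronic limit applies. No stereocentre is created, and any planar chirality caused by the nitro-bearing ring B disappears when the nitro group is removed. The step needs chemoselectivity, which the substrate secures because it offers one free hydroxyl and one activated carbon–halogen bond, fluoride being a far better nucleofuge here than nitrite. It also needs ring closure to beat oligomerisation, which slow addition to high dilution and the ortho-linked ring C–O–ring D turn, which folds the two termini towards each other, should favour. The substitution is irreversible, and carbonate in DMF at this temperature is too weak a nucleophile to attack the fluoroarene itself.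

Step 10
Reactants: 15 macrocyclic nitro diaryl ether tetramethyl ether
Product: 16 macrocyclic aniline tetramethyl ether (NH2 on ring B C2)
Conditions: H2 (1 atm), 10% Pd/C, EtOAc–MeOH, rt
Reagents that add atoms: none
Why: Catalytic hydrogenation of the aromatic nitro group to the aniline; no halogen or benzyl group remains, and diaryl and methyl ethers are inert.

Step 11
Reactants: 16 macrocyclic aniline tetramethyl ether
Product: 18 macrocyclic tetramethyl ether (ring B unsubstituted at C2), via macrocyclic arenediazonium hydrogen sulfate 17 (not isolated)
Conditions: NaNO2, H2SO4, AcOH–THF–H2O, 0 °C; then 50% aq. H3PO2, Cu2O (cat.), 0 °C to rt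
Reagents that add atoms: sodium nitrite, [Na+].[O-]N=O (supplies the outer nitrogen of 17; no reagent atom other than hydrogen remains in 18)
Why: Diazotisation followed by hydrodediazoniation with hypophosphorous acid, a radical chain in which the aryl radical takes hydrogen from the P–H bond faster than it can attack the neighbouring ring A.

Step 12
Reactants: 18 macrocyclic tetramethyl ether
Product: 19 target CNP0114693.0 (ring A C4, C5 and ring C C3, C4 hydroxyls free)
Conditions: BBr3 (10 equiv), CH2Cl2, −78 °C to rt; then MeOH, H2O, under argon
Reagents that add atoms: none
Why: Lewis-acid cleavage of the four aryl methyl ethers (boron–oxygen adduct, then bromide attack at methyl); the diaryl ether oxygens carry no sp3 carbon and are not cleaved, and work-up under inert gas protects the catechols from oxidation.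

## Compound list

1 | 3-hydroxy-4,5-dimethoxybenzaldehyde | O=Cc1cc(O)c(OC)c(OC)c1 | starting material
2 | 3,4-dimethoxy-5-(methoxymethoxy)benzaldehyde | COCOc1cc(C=O)cc(OC)c1OC | intermediate
3 | (2-hydroxybenzyl)triphenylphosphonium bromide | Oc1ccccc1C[P+](c1ccccc1)(c1ccccc1)c1ccccc1.[Br-] | starting material
4 | potassium 2-[(triphenylphosphoranylidene)methyl]phenoxide | [K+].[O-]c1ccccc1C=P(c1ccccc1)(c1ccccc1)c1ccccc1 | intermediate
5 | 2-[2-(3,4-dimethoxy-5-(methoxymethoxy)phenyl)ethenyl]phenol (E/Z mixture) | COCOc1cc(C=Cc2ccccc2O)cc(OC)c1OC | intermediate
6 | 2-[2-(3,4-dimethoxy-5-(methoxymethoxy)phenyl)ethyl]phenol | COCOc1cc(CCc2ccccc2O)cc(OC)c1OC | intermediate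
7 | 2-fluoro-3,4-dimethoxybenzaldehyde | O=Cc1ccc(OC)c(OC)c1F | starting material
8 | 2-{2-[2-(3,4-dimethoxy-5-(methoxymethoxy)phenyl)ethyl]phenoxy}-3,4-dimethoxybenzaldehyde | COCOc1cc(CCc2ccccc2Oc2c(C=O)ccc(OC)c2OC)cc(OC)c1OC | intermediate
9 | 4-(bromomethyl)-1-fluoro-2-nitrobenzene | [O-][N+](=O)c1cc(CBr)ccc1F | starting material
10 | (4-fluoro-3-nitrobenzyl)triphenylphosphonium bromide | [O-][N+](=O)c1cc(C[P+](c2ccccc2)(c2ccccc2)c2ccccc2)ccc1F.[Br-] | intermediate
11 | (4-fluoro-3-nitrobenzylidene)triphenylphosphorane | [O-][N+](=O)c1cc(C=P(c2ccccc2)(c2ccccc2)c2ccccc2)ccc1F | intermediate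
12 | 1-[2-(4-fluoro-3-nitrophenyl)ethenyl]-2-{2-[2-(3,4-dimethoxy-5-(methoxymethoxy)phenyl)ethyl]phenoxy}-3,4-dimethoxybenzene (E/Z mixture) | COCOc1cc(CCc2ccccc2Oc2c(C=Cc3ccc(F)c([N+](=O)[O-])c3)ccc(OC)c2OC)cc(OC)c1OC | intermediate
13 | 1-[2-(4-fluoro-3-nitrophenyl)ethyl]-2-{2-[2-(3,4-dimethoxy-5-(methoxymethoxy)phenyl)ethyl]phenoxy}-3,4-dimethoxybenzene | COCOc1cc(CCc2ccccc2Oc2c(CCc3ccc(F)c([N+](=O)[O-])c3)ccc(OC)c2OC)cc(OC)c1OC | intermediate
14 | 5-{2-[2-(6-(2-(4-fluoro-3-nitrophenyl)ethyl)-2,3-dimethoxyphenoxy)phenyl]ethyl}-2,3-dimethoxyphenol | Oc1cc(CCc2ccccc2Oc2c(CCc3ccc(F)c([N+](=O)[O-])c3)ccc(OC)c2OC)cc(OC)c1OC | intermediate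
15 | macrocyclic nitro diaryl ether tetramethyl ether (NO2 on ring B C2) | COc1cc2cc(c1OC)Oc1ccc(cc1[N+](=O)[O-])CCc1ccc(OC)c(OC)c1Oc1ccccc1CC2 | intermediate
16 | macrocyclic aniline tetramethyl ether (NH2 on ring B C2) | COc1cc2cc(c1OC)Oc1ccc(cc1N)CCc1ccc(OC)c(OC)c1Oc1ccccc1CC2 | intermediate
17 | macrocyclic arenediazonium hydrogen sulfate (N2+ on ring B C2) | COc1cc2cc(c1OC)Oc1ccc(cc1[N+]#N)CCc1ccc(OC)c(OC)c1Oc1ccccc1CC2.OS(=O)(=O)[O-] | intermediate
18 | macrocyclic tetramethyl ether of the target | COc1cc2cc(c1OC)Oc1ccc(cc1)CCc1ccc(OC)c(OC)c1Oc1ccccc1CC2 | intermediate
19 | CNP0114693.0 | Oc1cc2cc(c1O)Oc1ccc(cc1)CCc1ccc(O)c(O)c1Oc1ccccc1CC2 | target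

## Step count and risk

Total step count: 12. Longest linear sequence: 11 steps (steps 1 to 4 and 6 to 12); step 5 is a one-step side branch.

**Step 9 (key step).** The open chain has two flexible ethylene bridges and may not fold, so intermolecular etherification to dimers and oligomers could outrun ring closure. If closure is slow, displacement of fluoride by traces of water or of dimethylamine from DMF could compete. The fallback closes the macrocycle at the ring B–ring C bridge instead. It sets out from 8.
- Hydrolysis of the MOM acetal (aqueous HCl, THF) would give 2-{2-[2-(3-hydroxy-4,5-dimethoxyphenyl)ethyl]phenoxy}-3,4-dimethoxybenzaldehyde F1.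
- SNAr of its phenoxide with purchased 4-fluorobenzaldehyde (O=Cc1ccc(F)cc1; K2CO3, DMF, 120 °C) would give the dialdehyde 2-{2-[2-(3-(4-formylphenoxy)-4,5-dimethoxyphenyl)ethyl]phenoxy}-3,4-dimethoxybenzaldehyde F2.
- Intramolecular McMurry coupling (TiCl4, Zn, THF, reflux, high dilution) would give the macrocyclic stilbene tetramethyl ether F3.
- Hydrogenation (H2, Pd/C) would come back to the route at 18.

**Step 4.** The methoxy group para to the formyl group weakens the activation and the fluorine is flanked by a methoxy group, so addition of the phenoxide may be sluggish and the aldehyde may degrade at the temperature needed. The fallback sets out from 6 and replaces SNAr by a copper-catalysed Ullmann etherification with purchased 2-bromo-3,4-dimethoxybenzaldehyde (O=Cc1ccc(OC)c(OC)c1Br; CuI, N,N-dimethylglycine, Cs2CO3, dioxane, 100 °C). It comes back at 8 and makes no new compound.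

**Step 6.** Fluoride may be lost before olefination, through attack of the ylide carbon or the base at the fluorine-bearing carbon, or through electron transfer to the nitroarene. The fallback reverses the polarity of the olefination. It sets out from 8.
- Reduction with NaBH4 in MeOH would give the benzylic alcohol F4.
- The Appel reaction (CBr4, PPh3, CH2Cl2) would give the benzylic bromide F5.
- PPh3 in toluene would give the phosphonium bromide F6.
- NaN(SiMe3)2 at −78 °C would give the ylide F7, which would be condensed with purchased 4-fluoro-3-nitrobenzaldehyde (O=Cc1ccc(F)c([N+](=O)[O-])c1), coming back at 12.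

**Step 7.** Saturation of the conjugated stilbene by diimide may stay incomplete, and sulfinate formed from the reagent may slowly displace fluoride. The fallback avoids the alkene altogether. It sets out from 8.
- Methylenation (Ph3PCH3Br, KOtBu, THF) would give the styrene F8.
- Hydroboration with 9-BBN would give the B-alkyl borane F9.
- Suzuki–Miyaura coupling of F9 in the same flask with purchased 4-bromo-1-fluoro-2-nitrobenzene ([O-][N+](=O)c1cc(Br)ccc1F; PdCl2(dppf), K3PO4, THF–DMF–H2O, 50 °C) would come back at 13, bypassing steps 5 to 7.

**Step 11.** The aryl radical or cation formed ortho to the diaryl ether oxygen may cyclise onto ring A (Pschorr-type closure to a dibenzofuran) or be trapped by water, instead of being reduced. The fallback sets out from 15 and removes the nitro group directly by palladium-catalysed reductive denitration (Pd(acac)2, BrettPhos, K3PO4, 2-propanol, dioxane, 130 °C). It comes back at 18 without passing through 16 and 17 and makes no new compound.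

## Further compounds

F1 | step 9 | 2-{2-[2-(3-hydroxy-4,5-dimethoxyphenyl)ethyl]phenoxy}-3,4-dimethoxybenzaldehyde | Oc1cc(CCc2ccccc2Oc2c(C=O)ccc(OC)c2OC)cc(OC)c1OC
F2 | step 9 | 2-{2-[2-(3-(4-formylphenoxy)-4,5-dimethoxyphenyl)ethyl]phenoxy}-3,4-dimethoxybenzaldehyde | O=Cc1ccc(Oc2cc(CCc3ccccc3Oc3c(C=O)ccc(OC)c3OC)cc(OC)c2OC)cc1
F3 | step 9 | macrocyclic stilbene tetramethyl ether (CH=CH between ring B and ring C, geometry open) | COc1cc2cc(c1OC)Oc1ccc(cc1)C=Cc1ccc(OC)c(OC)c1Oc1ccccc1CC2
F0 | step 4 | none | none
F4 | step 6 | (2-{2-[2-(3,4-dimethoxy-5-(methoxymethoxy)phenyl)ethyl]phenoxy}-3,4-dimethoxyphenyl)methanol | COCOc1cc(CCc2ccccc2Oc2c(CO)ccc(OC)c2OC)cc(OC)c1OC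
F5 | step 6 | 1-(bromomethyl)-2-{2-[2-(3,4-dimethoxy-5-(methoxymethoxy)phenyl)ethyl]phenoxy}-3,4-dimethoxybenzene | COCOc1cc(CCc2ccccc2Oc2c(CBr)ccc(OC)c2OC)cc(OC)c1OC
F6 | step 6 | (2-{2-[2-(3,4-dimethoxy-5-(methoxymethoxy)phenyl)ethyl]phenoxy}-3,4-dimethoxybenzyl)triphenylphosphonium bromide | COCOc1cc(CCc2ccccc2Oc2c(C[P+](c3ccccc3)(c3ccccc3)c3ccccc3)ccc(OC)c2OC)cc(OC)c1OC.[Br-]
F7 | step 6 | (2-{2-[2-(3,4-dimethoxy-5-(methoxymethoxy)phenyl)ethyl]phenoxy}-3,4-dimethoxybenzylidene)triphenylphosphorane | COCOc1cc(CCc2ccccc2Oc2c(C=P(c3ccccc3)(c3ccccc3)c3ccccc3)ccc(OC)c2OC)cc(OC)c1OC
F8 | step 7 | 1-ethenyl-2-{2-[2-(3,4-dimethoxy-5-(methoxymethoxy)phenyl)ethyl]phenoxy}-3,4-dimethoxybenzene | COCOc1cc(CCc2ccccc2Oc2c(C=C)ccc(OC)c2OC)cc(OC)c1OC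
F9 | step 7 | 9-[2-(2-{2-[2-(3,4-dimethoxy-5-(methoxymethoxy)phenyl)ethyl]phenoxy}-3,4-dimethoxyphenyl)ethyl]-9-borabicyclo[3.3.1]nonane | COCOc1cc(CCc2ccccc2Oc2c(CCB3C4CCCC3CCC4)ccc(OC)c2OC)cc(OC)c1OC
F0 | step 11 | none | none
A1 | alternative 1 | seco bis(halophenol): ring A 3,5-dibromo-4-hydroxyphenyl, ring B 3,5-dichloro-4-hydroxyphenyl | Oc1c(Br)cc(CCc2ccccc2Oc2c(CCc3cc(Cl)c(O)c(Cl)c3)ccc(OC)c2OC)cc1Br
A2 | alternative 1 | macrocyclic bromophenol diaryl ether with dichloro ring B | Brc1cc2cc(c1O)Oc1c(Cl)cc(cc1Cl)CCc1ccc(OC)c(OC)c1Oc1ccccc1CC2
A3 | alternative 2 | seco arylacetic acid: [4-(5-{2-[2-(2,3-dimethoxyphenoxy)phenyl]ethyl}-2,3-dimethoxyphenoxy)phenyl]acetic acid | COc1cc(CCc2ccccc2Oc2cccc(OC)c2OC)cc(Oc2ccc(CC(=O)O)cc2)c1OC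
A4 | alternative 2 | acid chloride of A3 | COc1cc(CCc2ccccc2Oc2cccc(OC)c2OC)cc(Oc2ccc(CC(=O)Cl)cc2)c1OC
A5 | alternative 2 | macrocyclic deoxybenzoin tetramethyl ether with the ketone on ring C | COc1cc2cc(c1OC)Oc1ccc(cc1)CC(=O)c1ccc(OC)c(OC)c1Oc1ccccc1CC2
A6 | alternative 3 | seco ynol ether–pyrone: ring A C3 ethynyl ether, 2-pyrone acylated at C5 by the ring C arylacetyl unit | C#COc1cc(CCc2ccccc2Oc2c(CC(=O)c3ccc(=O)oc3)ccc(OC)c2OC)cc(OC)c1OC
A7 | alternative 3 | macrocyclic deoxybenzoin tetramethyl ether with the ketone on ring B | COc1cc2cc(c1OC)Oc1ccc(cc1)C(=O)Cc1ccc(OC)c(OC)c1Oc1ccccc1CC2
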